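Of the constants I take first 42.0 M⁻¹ s⁻¹ and 0.134 M⁻¹ s⁻¹: in both of these steps E meets G.

| setting | south-east | north | east | west |
|---|---|---|---|---|
| G | 20 mM | 20 mM | 20 mM | 20 mM |
| E | 0.050 mM | 0.10 mM | 0.20 mM | 0.40 mM |
| time | 30 min | 30 min | 30 min | 30 min |

    G + E ⇌ J + E, rate k1*[G]*[E] forward; the back reaction follows from the equilibrium constant (K1 = 22, k1 = 42.0 M⁻¹ s⁻¹)
    Z + E ⇌ D + E, rate k2*[E]*[Z] forward; the back reaction follows from the equilibrium constant (K2 = 6.8, k2 = 4.12 M⁻¹ s⁻¹)
    J + E ⇌ Z + E, rate k3*[E]*[J] forward; the back reaction follows from the equilibrium constant (K3 = 1.88, k3 = 1.06 M⁻¹ s⁻¹)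
    G + E → G.E (k4 = 0.134 M⁻¹ s⁻¹)

- amount of J at the end, in percent of the G charged for south-east, north, east, west, in this order
- how that number moves from the first to the last of them (hardly changes / rises, then falls / falls all the way / rises all the way / falls, then rises)

- "hardly changes" means that all values lie within two and a half points (for a concentration: within two and a half percent of the largest)
- run time (south-east): 30 min

I keep a ledger of the G. Its forward turning into J and the loss of E to G.E run on the same product [G][E], so their ratio stays constant:

N = 42.0 M⁻¹ s⁻¹ / 0.134 M⁻¹ s⁻¹ = 313

This N is the moles of G turned forward per mole of E lost to G.E, the turnover number. I leave out every back reaction. Let g be the G charged and c the E charged.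

The first entry is the cost. Turning g once costs

B = g / N = 0.0638 mM of E.

South-east holds 0.050 mM of E, less than that cost, so there E is the limiting reagent. Its books close with G∞ = g − Nc = 4.33 mM unturned, which in this ledger gives J 78.4% of the charge. As G nears G∞ in south-east, E falls with the time τ = 1/(k4 G∞) = 28.7 min, about the run time, so in my reckoning the south-east run ends short of that close. I count all G turned as J, and since E = (G − G∞)/N, the rate law integrates to

G = G∞ / (1 − y), with y = (Nc/g) e^(−t/τ)

J in south-east ≈ 70.1%

The second entry is the surplus. North, east and west each charge more than the cost, so in this ledger S = c − B of E survives the turning of G. I count S over the whole run, carrying J on to Z, and J keeps the share e^(−k3 S t):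

north: 93.3%

east: 77.1%

west: 52.7%

My row is highest at north, so I commit to a rise and then a fall.

The forecast gives 66%, 87%, 76% and 57%, shape rises, then falls, on the ground: “The catalyst dies by reacting with G”.

The simulation gives 67.0%, 87.2%, 77.3% and 57.6%, shape rises, then falls, and north stands farthest from my row, by 6.1 percentage points.

In south-east G.E stands at 89.9% of the catalyst after 30.0 min, and N times that loss is 70.5% of the G charged, beside the 68.5% that has left G. In west E still stands at 80.4% of the catalyst after 9.00 min, against 36.9% in south-east, and by 30.0 min the G.E of west, 27.7% of its catalyst, times N comes to 174% of the G charged, so forward turnover there has passed the charge while G stands at 2.67%.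

All constants are made up; what happens was integrated by code.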